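**Retrosynthetic overview**

1. Feature: with the oxolane numbered O1/C2/C3/C4/C5, the target is meso, with the aryls at C2 and C5 cis, the CH2OH arms at C3 and C4 cis, and each aryl trans to its neighbouring arm; this is the array of the oxolane ring (O7, C1, C2, C3, C4) inside the exo furan–maleic anhydride adduct once its C5=C6 alkene is cut, the two cut carbons standing where the aryls belong.
2. Last disconnections: the two phenol O–benzyl groups and the two CH2O–acetyl groups; then both C2–aryl and C5–aryl bonds in one operation, back to the meso oxolane-2,5-dicarboxylic acid and two equivalents of a 4-(benzyloxy)-3,5-dimethoxyphenyl bromide (twofold decarboxylative C(sp3)–C(sp2) cross-coupling).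
3. The diacid comes from oxidative cleavage of the 7-oxanorbornene alkene after reduction of the anhydride to the diol and acetylation; the bicycle comes from furan and maleic anhydride.
4. Ring order: the oxolane is the only non-aromatic ring of the target; it is present from furan and gains its C3/C4 stereocentres in the Diels–Alder step 1. The carbocyclic bridge is opened in step 4, and the key step closes no ring.

Key step: step 6

Remark: the target has a mirror plane through O1 and the midpoint of C3–C4 (meso), so only relative configuration is controlled. Compound 11 is the one chiral compound of the main route; it should form as a racemate and is drawn as one enantiomer.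

**Route**

Step 1
Reactants: 1 furan; 2 maleic anhydride
Product: 3 exo-7-oxabicyclo[2.2.1]hept-5-ene-2,3-dicarboxylic anhydride (meso)
Conditions: furan (1.5 equiv), toluene, rt, 3 d; the adduct is collected by crystallisation
Reagents that add atoms: none
Why: Diels–Alder cycloaddition that is reversible at room temperature, so the thermodynamically preferred exo adduct should accumulate and crystallise, which sets C1, C2, C3 and C4 of the bicycle with the anhydride ring syn to the oxygen bridge.

Step 2
Reactants: 3 exo-7-oxabicyclo[2.2.1]hept-5-ene-2,3-dicarboxylic anhydride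
Product: 4 exo,exo-7-oxabicyclo[2.2.1]hept-5-ene-2,3-diyldimethanol (meso)
Conditions: LiAlH4 (2.5 equiv), THF, 0 °C to rt; aqueous NaOH work-up
Reagents that add atoms: none
Why: hydride reduction of a cyclic anhydride to the 1,4-diol, kept at or below room temperature to avoid retro-Diels–Alder cleavage; no stereocentre is touched.

Step 3
Reactants: 4 exo,exo-7-oxabicyclo[2.2.1]hept-5-ene-2,3-diyldimethanol
Product: 5 exo,exo-7-oxabicyclo[2.2.1]hept-5-ene-2,3-diylbis(methylene) diacetate (meso)
Conditions: Ac2O, pyridine, DMAP (cat.), CH2Cl2, 0 °C to rt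
Reagents that add atoms: acetic anhydride, CC(=O)OC(C)=O
Why: DMAP-catalysed acylation of two primary alcohols, which masks them against the oxidant of step 4 and against lactonisation with the acids formed there.

Step 4
Reactants: 5 exo,exo-7-oxabicyclo[2.2.1]hept-5-ene-2,3-diylbis(methylene) diacetate
Product: 7 meso-3,4-bis(acetoxymethyl)oxolane-2,5-dicarboxylic acid (2,5-cis; 3,4-cis; 2,3-trans), via 2,5-diformyl diacetate 6 (not isolated)
Conditions: RuCl3·xH2O (3 mol%), NaIO4 (4.5 equiv), EtOAc/MeCN/H2O, 0 °C to rt; acidify, extract with EtOAc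
Reagents that add atoms: sodium periodate, [Na+].[O-]I(=O)(=O)=O; water, O
Why: oxidative cleavage of a 1,2-disubstituted alkene by RuO4 generated in the flask from RuCl3 and NaIO4 should pass through the dialdehyde to the diacid; only the C5=C6 bond is broken, so the two CO2H groups stay cis to each other and trans to the CH2OAc arms.

Step 5
Reactants: 8 4-bromo-2,6-dimethoxyphenol; 9 benzyl bromide
Product: 10 2-(benzyloxy)-5-bromo-1,3-dimethoxybenzene
Conditions: K2CO3 (1.5 equiv), DMF, rt
Reagents that add atoms: none
Why: Williamson ether synthesis of a phenoxide with a benzylic bromide; the aryl C–Br bond is inert under these conditions.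

Step 6
Reactants: 7 meso-3,4-bis(acetoxymethyl)oxolane-2,5-dicarboxylic acid; 10 2-(benzyloxy)-5-bromo-1,3-dimethoxybenzene (3 equiv, two are consumed)
Product: 12 meso-{2,5-bis[4-(benzyloxy)-3,5-dimethoxyphenyl]oxolane-3,4-diyl}bis(methylene) diacetate, via monoaryl monoacid 11 (not isolated)
Conditions: Ir[dF(CF3)ppy]2(dtbbpy)PF6 (2 mol%), NiCl2(dme) (20 mol%), 4,4'-di-tert-butyl-2,2'-bipyridine (25 mol%), Cs2CO3 (3 equiv), degassed DMF, blue LEDs (450 nm), rt
Reagents that add atoms: none
Why: The photoexcited iridium complex (trivalent iridium) oxidises each caesium carboxylate by single-electron transfer, CO2 is lost and a flattened, nucleophilic alpha-oxy radical forms at C2 and later at C5; the aryl nickel bromide (divalent nickel) from oxidative addition of 10 to zerovalent nickel captures it, and reductive elimination from the trivalent alkyl(aryl)nickel makes the C–aryl bond while the reduced photocatalyst (divalent iridium) returns nickel to the zerovalent state. The closest known reaction type is the metallaphotoredox decarboxylative arylation of alpha-oxy acids such as oxolane-2-carboxylic acid and furanosyl acids with aryl bromides, used here twice on one ring by way of monoacid 11. No ring is closed. The new stereocentres C2 and C5 are each controlled by the adjacent stereocentre (C3 for C2, C4 for C5): the bulky bipyridine-ligated aryl nickel unit should bind the radical face anti to the neighbouring CH2OAc arm, and stereoretentive reductive elimination then places the aryl trans to that arm, as in 1,2-trans C-arylation of furanosyl radicals. The step needs facial selectivity at both radicals and cross-coupling in preference to hydrogen-atom quenching; because the C3 and C4 arms are cis, two independent trans deliveries converge on the 2,5-cis diaryl meso array, and the excess of 10 and base should keep aryl nickel available for the second event.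

Step 7
Reactants: 12 meso-{2,5-bis[4-(benzyloxy)-3,5-dimethoxyphenyl]oxolane-3,4-diyl}bis(methylene) diacetate
Product: 13 meso-{2,5-bis[4-(benzyloxy)-3,5-dimethoxyphenyl]oxolane-3,4-diyl}dimethanol
Conditions: K2CO3 (0.3 equiv), MeOH/THF, rt
Reagents that add atoms: none
Why: methoxide-catalysed transesterification (Zemplén-type deacetylation) should remove both acetates as methyl acetate; the aryl benzyl ethers and the oxolane are inert and no stereocentre bears an acidic hydrogen.

Step 8
Reactants: 13 meso-{2,5-bis[4-(benzyloxy)-3,5-dimethoxyphenyl]oxolane-3,4-diyl}dimethanol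
Product: 14 [(2R,3S,4R,5S)-2,5-bis(4-hydroxy-3,5-dimethoxyphenyl)oxolane-3,4-diyl]dimethanol (meso; the target)
Conditions: H2 (1 atm), 10% Pd/C, EtOAc/MeOH, rt, stopped at consumption of 13
Reagents that add atoms: none
Why: heterogeneous hydrogenolysis of aryl benzyl ethers over Pd/C, which under neutral low-pressure conditions should be much faster than cleavage of the ring C2–O and C5–O benzylic bonds, so all four stereocentres are kept.

**Compound list**

1 | furan | c1ccoc1 | starting material
2 | maleic anhydride | O=C1OC(=O)C=C1 | starting material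
3 | exo-7-oxabicyclo[2.2.1]hept-5-ene-2,3-dicarboxylic anhydride (meso; anhydride ring syn to the O bridge) | C1=C[C@H]2O[C@@H]1[C@@H]3C(=O)OC(=O)[C@H]23 | intermediate
4 | exo,exo-7-oxabicyclo[2.2.1]hept-5-ene-2,3-diyldimethanol (meso) | C1=C[C@H]2O[C@@H]1[C@H](CO)[C@@H]2CO | intermediate
5 | exo,exo-7-oxabicyclo[2.2.1]hept-5-ene-2,3-diylbis(methylene) diacetate (meso) | C1=C[C@H]2O[C@@H]1[C@H](COC(C)=O)[C@@H]2COC(C)=O | intermediate
6 | meso-(2,5-diformyloxolane-3,4-diyl)bis(methylene) diacetate (2,5-cis; 3,4-cis; 2,3-trans; not isolated) | O=C[C@H]1O[C@@H](C=O)[C@H](COC(C)=O)[C@@H]1COC(C)=O | intermediate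
7 | meso-3,4-bis(acetoxymethyl)oxolane-2,5-dicarboxylic acid (2,5-cis; 3,4-cis; 2,3-trans) | OC(=O)[C@H]1O[C@@H](C(=O)O)[C@H](COC(C)=O)[C@@H]1COC(C)=O | intermediate
8 | 4-bromo-2,6-dimethoxyphenol | COc1cc(Br)cc(OC)c1O | starting material
9 | benzyl bromide | BrCc1ccccc1 | starting material
10 | 2-(benzyloxy)-5-bromo-1,3-dimethoxybenzene | COc1cc(Br)cc(OC)c1OCc2ccccc2 | intermediate
11 | rac-3,4-bis(acetoxymethyl)-5-[4-(benzyloxy)-3,5-dimethoxyphenyl]oxolane-2-carboxylic acid (aryl and CO2H cis; each trans to its neighbouring CH2OAc; not isolated) | COc1cc([C@H]2O[C@@H](C(=O)O)[C@H](COC(C)=O)[C@@H]2COC(C)=O)cc(OC)c1OCc3ccccc3 | intermediate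
12 | meso-{2,5-bis[4-(benzyloxy)-3,5-dimethoxyphenyl]oxolane-3,4-diyl}bis(methylene) diacetate (2,5-cis; 3,4-cis; 2,3-trans) | COc1cc([C@H]2O[C@@H](c3cc(OC)c(OCc4ccccc4)c(OC)c3)[C@H](COC(C)=O)[C@@H]2COC(C)=O)cc(OC)c1OCc5ccccc5 | intermediate
13 | meso-{2,5-bis[4-(benzyloxy)-3,5-dimethoxyphenyl]oxolane-3,4-diyl}dimethanol | COc1cc([C@H]2O[C@@H](c3cc(OC)c(OCc4ccccc4)c(OC)c3)[C@H](CO)[C@@H]2CO)cc(OC)c1OCc5ccccc5 | intermediate
14 | [(2R,3S,4R,5S)-2,5-bis(4-hydroxy-3,5-dimethoxyphenyl)oxolane-3,4-diyl]dimethanol (meso) | COc1cc([C@H]2O[C@@H](c3cc(OC)c(O)c(OC)c3)[C@H](CO)[C@@H]2CO)cc(OC)c1O | target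

**Step count**

Total steps: 8. Longest linear sequence: 7 (steps 1, 2, 3, 4, 6, 7, 8); step 5 is a one-step side branch.

**Steps most likely to fail**

Step 6 (twofold decarboxylative arylation). Oxidative addition of the electron-rich bromide to zerovalent nickel may be slow, and the cis-2,5-dicarboxylate may sequester nickel. The alpha-oxy radicals would then be quenched by hydrogen abstraction, or the reaction would stall after the first arylation. The fallback supplies the aryl as a nucleophile and generates the radical from a redox-active ester. From 7, esterification with N-hydroxyphthalimide (N,N'-diisopropylcarbodiimide, DMAP cat., CH2Cl2) should give the bis(N-phthalimidoyl) ester F1. From 10, bromine–lithium exchange (n-BuLi, THF, −78 °C) should give the aryllithium F2, and ZnCl2 should convert it into the arylzinc chloride F3. Nickel-catalysed decarboxylative Negishi arylation of F1 with F3 (NiCl2(dme), 4,4'-di-tert-butyl-2,2'-bipyridine, THF/DMF, rt) should then deliver both aryls under the same adjacent-arm control and rejoin the route at 12.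

Step 8 (hydrogenolysis). Over-reduction is possible: the ring C2–O or C5–O benzylic bonds may be cleaved alongside the benzyl ethers, opening the oxolane. The fallback avoids hydrogen by carrying the phenols as silyl ethers. From 8, silylation (triisopropylsilyl chloride, imidazole, DMF) should give the silyl ether F4. Coupling of F4 with 7 under the conditions of step 6 should give the bis(silyl ether) diacetate F5. Tetrabutylammonium fluoride buffered with AcOH (THF, 0 °C) should give the bisphenol diacetate F6. Methanolysis (K2CO3, MeOH, rt; NH4Cl work-up) should then come back to the route at 14.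

Step 4 (oxidative cleavage). RuO4 may over-oxidise the ether alpha-C–H bonds, and the water-soluble diacid may be lost on work-up. The fallback is stepwise. From 5, dihydroxylation on the exo face (OsO4 cat., N-methylmorpholine N-oxide, acetone/H2O) should give the exo-cis-diol F7. Glycol cleavage (NaIO4, THF/H2O) should give dialdehyde 6. Pinnick oxidation (NaClO2, NaH2PO4, 2-methyl-2-butene, t-BuOH/H2O) should return to the route at 7.

**Further compounds**

F1 | step 6 | meso-bis(1,3-dioxoisoindolin-2-yl) 3,4-bis(acetoxymethyl)oxolane-2,5-dicarboxylate (2,5-cis; 3,4-cis; 2,3-trans) | O=C(ON1C(=O)c2ccccc2C1=O)[C@H]3O[C@@H](C(=O)ON4C(=O)c5ccccc5C4=O)[C@H](COC(C)=O)[C@@H]3COC(C)=O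
F2 | step 6 | [4-(benzyloxy)-3,5-dimethoxyphenyl]lithium | [Li]c1cc(OC)c(OCc2ccccc2)c(OC)c1
F3 | step 6 | [4-(benzyloxy)-3,5-dimethoxyphenyl]zinc chloride | Cl[Zn]c1cc(OC)c(OCc2ccccc2)c(OC)c1
F4 | step 8 | (4-bromo-2,6-dimethoxyphenoxy)tri(propan-2-yl)silane | COc1cc(Br)cc(OC)c1O[Si](C(C)C)(C(C)C)C(C)C
F5 | step 8 | meso-{2,5-bis[3,5-dimethoxy-4-(triisopropylsilyloxy)phenyl]oxolane-3,4-diyl}bis(methylene) diacetate (2,5-cis; 3,4-cis; 2,3-trans) | COc1cc([C@H]2O[C@@H](c3cc(OC)c(O[Si](C(C)C)(C(C)C)C(C)C)c(OC)c3)[C@H](COC(C)=O)[C@@H]2COC(C)=O)cc(OC)c1O[Si](C(C)C)(C(C)C)C(C)C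
F6 | step 8 | meso-[2,5-bis(4-hydroxy-3,5-dimethoxyphenyl)oxolane-3,4-diyl]bis(methylene) diacetate (2,5-cis; 3,4-cis; 2,3-trans) | COc1cc([C@H]2O[C@@H](c3cc(OC)c(O)c(OC)c3)[C@H](COC(C)=O)[C@@H]2COC(C)=O)cc(OC)c1O
F7 | step 4 | exo,exo-5,6-dihydroxy-7-oxabicyclo[2.2.1]heptane-exo,exo-2,3-diylbis(methylene) diacetate (meso) | O[C@H]1[C@@H](O)[C@H]2O[C@@H]1[C@H](COC(C)=O)[C@@H]2COC(C)=O
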